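**Plan**
- Cuts: first the C3–C1′ bond between the pyridine and the dienyl chain. Then, together, the two aryl bonds C4a–C5 and C7–C7a of the five-membered ring.
- Enabling feature (cyclopenta[c]pyridine numbering C1, N2, C3, C4, C4a, C5, C6, C7, C7a): the non-aromatic atoms C7(=O)–C6(Me)(OMe)–C5(OH)–CO2Me form a linear four-carbon diacid chain with one tertiary C–O centre. This is the citramalic acid skeleton, and it is held to the pyridine ring only through the adjacent carbons C4a and C7a.
- Forward: (S)-citramalic acid is taken in six steps to a non-enolisable 3-oxo diester. A 4-iodo-5-bromopyridine is metallated twice in one flask and closes the carbocycle onto it. The side chain (four steps) is joined last by cross-coupling at C3.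
- Stereochemistry: C6 comes unchanged from (S)-citramalic acid. C5 is induced by C6 through magnesium chelation during the aryl addition. C5′ comes from (S)-2-methylbutan-1-ol, and both alkenes come from E-selective Wittig and boron–Wittig olefinations.

Key step: step 7

Remark: the carbinol carbon created by the enolate hydroxylation is carried as a mixture of epimers, because it later becomes the ketone carbon, so its descriptor is left open in the SMILES. All five starting materials are taken as commercial.

Step 1
Reactants: 1 (S)-citramalic acid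
Product: 2 dimethyl (2S)-2-hydroxy-2-methylbutanedioate
Conditions: MeOH, H2SO4 (cat.), reflux
Reagents that add atoms: methanol, SMILES CO
Why: Fischer esterification converts both carboxyl groups under acid catalysis and breaks no bond to the tertiary carbinol carbon, so its configuration is retained.

Step 2
Reactants: 2 dimethyl (2S)-2-hydroxy-2-methylbutanedioate
Product: 4 dimethyl (2S,3RS)-2,3-dihydroxy-2-methylbutanedioate, via dilithium alkoxide enolate 3 (not isolated)
Conditions: LiN(SiMe3)2 (2.2 equiv), THF, −78 → −40 °C; (camphorsulfonyl)oxaziridine, −78 °C; AcOH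
Reagents that add atoms: (camphorsulfonyl)oxaziridine (either enantiomer), SMILES CC1(C)C2CCC13CS(=O)(=O)N4OC34C2
Why: Fráter–Seebach-type double deprotonation gives an alkoxide enolate that cannot expel its β-oxygen (an O-methylated substrate would lose methoxide by E1cB), and Davis-type oxaziridine hydroxylation of this enolate installs the C3 oxygen, whose configuration is irrelevant because it is oxidised in step 6.

Step 3
Reactants: 4 dimethyl (2S,3RS)-2,3-dihydroxy-2-methylbutanedioate
Product: 5 dimethyl (2S,3RS)-3-[(tert-butyldimethylsilyl)oxy]-2-hydroxy-2-methylbutanedioate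
Conditions: TBSCl, imidazole, DMF, rt
Reagents that add atoms: tert-butyldimethylsilyl chloride, SMILES CC(C)(C)[Si](C)(C)Cl
Why: Standard silylation with the silyl chloride and imidazole distinguishes the two hydroxyls sterically and caps only the secondary one, since tertiary alcohols are inert to this reagent.

Step 4
Reactants: 5 dimethyl (2S,3RS)-3-[(tert-butyldimethylsilyl)oxy]-2-hydroxy-2-methylbutanedioate
Product: 6 dimethyl (2S,3RS)-3-[(tert-butyldimethylsilyl)oxy]-2-methoxy-2-methylbutanedioate
Conditions: MeOTf, 2,6-di-tert-butyl-4-methylpyridine, CH2Cl2, reflux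
Reagents that add atoms: methyl trifluoromethanesulfonate, SMILES COS(=O)(=O)C(F)(F)F
Why: O-alkylation of a hindered tertiary alcohol with methyl triflate and a non-nucleophilic pyridine base is a known, essentially neutral etherification that avoids retro-aldol cleavage, silyl migration and β-elimination, and it leaves C2 untouched because only the O–H bond reacts.

Step 5
Reactants: 6 dimethyl (2S,3RS)-3-[(tert-butyldimethylsilyl)oxy]-2-methoxy-2-methylbutanedioate
Product: 7 dimethyl (2S,3RS)-3-hydroxy-2-methoxy-2-methylbutanedioate
Conditions: HF·pyridine, THF, 0 °C → rt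
Reagents that add atoms: none
Why: Acidic fluoride desilylation frees the secondary alcohol without the basic medium in which the C3 proton and the β-methoxy group could be lost by E1cB elimination.

Step 6
Reactants: 7 dimethyl (2S,3RS)-3-hydroxy-2-methoxy-2-methylbutanedioate
Product: 8 dimethyl (2S)-2-methoxy-2-methyl-3-oxobutanedioate
Conditions: Dess–Martin periodinane, CH2Cl2, rt; pentane, filtration; azeotropic drying (toluene)
Reagents that add atoms: none
Why: Dess–Martin oxidation of an α-hydroxy ester to the α-keto ester runs under neutral conditions, merges both C3 epimers into one compound and, with a non-aqueous work-up, avoids hydration or retro-Claisen cleavage of the non-enolisable ketone.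

Step 7
Reactants: 8 dimethyl (2S)-2-methoxy-2-methyl-3-oxobutanedioate; 9 5-bromo-2-chloro-4-iodopyridine
Product: 13 methyl (5R,6S)-3-chloro-5-hydroxy-6-methoxy-6-methyl-7-oxo-6,7-dihydro-5H-cyclopenta[c]pyridine-5-carboxylate, via pyridylmagnesium chloride 10 (not isolated), via chloromagnesium alkoxide 11 (not isolated), via C7a-lithiated alkoxide 12 (not isolated)
Conditions: 9, iPrMgCl·LiCl (1.05 equiv), THF, −40 °C; 8, −78 → −40 °C; n-BuLi (1.05 equiv), −90 → −60 °C; AcOH, −78 °C
Reagents that add atoms: none
Why: Proposed new method: the weaker carbon–iodine bond of 9 exchanges first with iPrMgCl·LiCl to give 10, which adds to the C5 ketone of 8 (flanked by two acyl carbons and hence the most electrophilic carbonyl) to form C4a–C5 and alkoxide 11; n-BuLi then exchanges the neighbouring bromide, either directly or after butyl transfer to the alkoxide-bound magnesium, and the C7a carbanion 12 attacks the C7 ester and expels methoxide to form C7–C7a. The closest known reaction types are the addition of exchange-derived heteroaryl Grignard reagents to α-keto esters, the Parham cycloacylation of o-haloaryl esters and the iPrMgCl/n-BuLi exchange protocol for bromoarenes that carry a magnesiated heteroatom; only their pairing in one flask as a formal [3+2] annulation is untested. The carbocycle closes by a 5-exo-trig acyl substitution, whereas attack of C7a on the C5 ester would require a four-membered ring. C5 is set in the intermolecular addition under control of C6: a magnesium chelate of the ketone oxygen with the C6 methoxy group (aryl passing the methyl rather than the ester) and the alternative chelate with the C7 ester carbonyl (aryl passing methoxy rather than methyl) open the same face, which places CO2Me cis to OMe and gives 5R, while C6 itself is not touched. The step needs iodine to exchange before bromine and chlorine not at all, exchange to outrun butyl addition, and no proton transfer; these are secured by the graded carbon–halogen bond strengths, by both esters sitting on fully substituted carbons and by the absence of any enolisable hydrogen in 8. Temperatures at or below −40 °C and the cold AcOH quench are meant to keep 11 and the product alkoxide from retro-aldol cleavage, which would erase both ring stereocentres.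

Step 8
Reactants: 14 (S)-2-methylbutan-1-ol; 15 ethyl 2-(triphenyl-λ5-phosphanylidene)propanoate
Product: 17 ethyl (2E,4S)-2,4-dimethylhex-2-enoate, via (S)-2-methylbutanal 16 (not isolated)
Conditions: TEMPO (cat.), PhI(OAc)2, CH2Cl2, rt; then 15 (1.5 equiv), rt
Reagents that add atoms: none
Why: One-pot TEMPO/PhI(OAc)2 oxidation and Wittig olefination with a stabilised α-methyl ylide traps the volatile, epimerisable aldehyde in the flask and gives the E-trisubstituted enoate, as is usual for stabilised ylides.

Step 9
Reactants: 17 ethyl (2E,4S)-2,4-dimethylhex-2-enoate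
Product: 18 (2E,4S)-2,4-dimethylhex-2-en-1-ol
Conditions: i-Bu2AlH (2.2 equiv), CH2Cl2, −78 °C; aq potassium sodium tartrate
Reagents that add atoms: none
Why: 1,2-Reduction of an enoate with two equivalents of i-Bu2AlH at low temperature is the standard route to the allylic alcohol and affects neither the alkene geometry nor the allylic stereocentre.

Step 10
Reactants: 18 (2E,4S)-2,4-dimethylhex-2-en-1-ol
Product: 19 (2E,4S)-2,4-dimethylhex-2-enal
Conditions: MnO2, CH2Cl2, rt
Reagents that add atoms: none
Why: Allylic alcohol oxidation with activated MnO2 is neutral and chemoselective and stops at the enal without alkene isomerisation.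

Step 11
Reactants: 19 (2E,4S)-2,4-dimethylhex-2-enal; 20 bis(4,4,5,5-tetramethyl-1,3,2-dioxaborolan-2-yl)methane
Product: 22 2-[(1E,3E,5S)-3,5-dimethylhepta-1,3-dien-1-yl]-4,4,5,5-tetramethyl-1,3,2-dioxaborolane, via lithiated diborylmethane 21 (not isolated)
Conditions: 2,2,6,6-tetramethylpiperidine, n-BuLi, THF, 0 °C; 20, 0 °C; 19, −78 °C → rt
Reagents that add atoms: none
Why: In the boron–Wittig olefination the α-boryl carbanion adds to the aldehyde and syn boron–oxygen elimination from the less crowded adduct gives the E-alkenyl boronate, so the enal is extended to the (1E,3E)-dienyl boronate in one operation.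

Step 12
Reactants: 13 methyl (5R,6S)-3-chloro-5-hydroxy-6-methoxy-6-methyl-7-oxo-6,7-dihydro-5H-cyclopenta[c]pyridine-5-carboxylate; 22 2-[(1E,3E,5S)-3,5-dimethylhepta-1,3-dien-1-yl]-4,4,5,5-tetramethyl-1,3,2-dioxaborolane
Product: 23 methyl (5R,6S)-3-[(1E,3E,5S)-3,5-dimethylhepta-1,3-dien-1-yl]-5-hydroxy-6-methoxy-6-methyl-7-oxo-6,7-dihydro-5H-cyclopenta[c]pyridine-5-carboxylate
Conditions: Pd(OAc)2 (5 mol %), SPhos (10 mol %), K3PO4, THF/H2O, 40 °C
Reagents that add atoms: none
Why: In this Suzuki–Miyaura coupling the C3 chloride is a 2-chloropyridine para to the C7 acyl group and is therefore readily inserted by the zerovalent palladium–SPhos species formed from Pd(OAc)2, the alkenyl boronate transfers with retention of its E,E geometry, and the mild phosphate base at 40 °C should leave the methyl ester and the base-sensitive β-hydroxy ketone intact.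

**Compound list**
1 | (S)-citramalic acid, (2S)-2-hydroxy-2-methylbutanedioic acid | OC(=O)[C@@](C)(O)CC(=O)O | starting material
2 | dimethyl (2S)-2-hydroxy-2-methylbutanedioate | COC(=O)[C@@](C)(O)CC(=O)OC | intermediate
3 | dilithium alkoxide enolate of 2 | [Li+].[Li+].COC(=O)[C@@](C)([O-])C=C([O-])OC | intermediate
4 | dimethyl (2S,3RS)-2,3-dihydroxy-2-methylbutanedioate | COC(=O)[C@@](C)(O)C(O)C(=O)OC | intermediate
5 | dimethyl (2S,3RS)-3-[(tert-butyldimethylsilyl)oxy]-2-hydroxy-2-methylbutanedioate | COC(=O)[C@@](C)(O)C(O[Si](C)(C)C(C)(C)C)C(=O)OC | intermediate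
6 | dimethyl (2S,3RS)-3-[(tert-butyldimethylsilyl)oxy]-2-methoxy-2-methylbutanedioate | COC(=O)[C@@](C)(OC)C(O[Si](C)(C)C(C)(C)C)C(=O)OC | intermediate
7 | dimethyl (2S,3RS)-3-hydroxy-2-methoxy-2-methylbutanedioate | COC(=O)[C@@](C)(OC)C(O)C(=O)OC | intermediate
8 | dimethyl (2S)-2-methoxy-2-methyl-3-oxobutanedioate | COC(=O)[C@@](C)(OC)C(=O)C(=O)OC | intermediate
9 | 5-bromo-2-chloro-4-iodopyridine | Clc1cc(I)c(Br)cn1 | starting material
10 | (5-bromo-2-chloropyridin-4-yl)magnesium chloride (LiCl complex) | Clc1cc([Mg]Cl)c(Br)cn1 | intermediate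
11 | chloromagnesium alkoxide of dimethyl (2S,3R)-3-(5-bromo-2-chloropyridin-4-yl)-3-hydroxy-2-methoxy-2-methylbutanedioate | COC(=O)[C@@](C)(OC)[C@@](c1cc(Cl)ncc1Br)(O[Mg]Cl)C(=O)OC | intermediate
12 | the same alkoxide with lithium in place of bromine at the pyridine carbon that becomes C7a | COC(=O)[C@@](C)(OC)[C@@](c1cc(Cl)ncc1[Li])(O[Mg]Cl)C(=O)OC | intermediate
13 | methyl (5R,6S)-3-chloro-5-hydroxy-6-methoxy-6-methyl-7-oxo-6,7-dihydro-5H-cyclopenta[c]pyridine-5-carboxylate | Clc1cc2c(cn1)C(=O)[C@@](C)(OC)[C@@]2(O)C(=O)OC | intermediate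
14 | (S)-2-methylbutan-1-ol | CC[C@H](C)CO | starting material
15 | ethyl 2-(triphenyl-λ5-phosphanylidene)propanoate | CCOC(=O)C(C)=P(c1ccccc1)(c1ccccc1)c1ccccc1 | starting material
16 | (S)-2-methylbutanal | CC[C@H](C)C=O | intermediate
17 | ethyl (2E,4S)-2,4-dimethylhex-2-enoate | CC[C@H](C)/C=C(C)/C(=O)OCC | intermediate
18 | (2E,4S)-2,4-dimethylhex-2-en-1-ol | CC[C@H](C)/C=C(C)/CO | intermediate
19 | (2E,4S)-2,4-dimethylhex-2-enal | CC[C@H](C)/C=C(C)/C=O | intermediate
20 | bis(4,4,5,5-tetramethyl-1,3,2-dioxaborolan-2-yl)methane | CC1(C)OB(CB2OC(C)(C)C(C)(C)O2)OC1(C)C | starting material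
21 | lithio-bis(4,4,5,5-tetramethyl-1,3,2-dioxaborolan-2-yl)methane | [Li]C(B1OC(C)(C)C(C)(C)O1)B1OC(C)(C)C(C)(C)O1 | intermediate
22 | 2-[(1E,3E,5S)-3,5-dimethylhepta-1,3-dien-1-yl]-4,4,5,5-tetramethyl-1,3,2-dioxaborolane | CC[C@H](C)/C=C(C)/C=C/B1OC(C)(C)C(C)(C)O1 | intermediate
23 | methyl (5R,6S)-3-[(1E,3E,5S)-3,5-dimethylhepta-1,3-dien-1-yl]-5-hydroxy-6-methoxy-6-methyl-7-oxo-6,7-dihydro-5H-cyclopenta[c]pyridine-5-carboxylate | CC[C@H](C)/C=C(C)/C=C/c1cc2c(cn1)C(=O)[C@@](C)(OC)[C@@]2(O)C(=O)OC | target

**Totals**
Total step count: 12.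
Longest linear sequence: 8 steps (steps 1–7, then step 12).

**Steps most likely to fail**

Step 7.
- What may go wrong:
  - Butyl transfer to magnesium instead of bromine–lithium exchange, so that the second metalation stalls.
  - Butyl addition to an ester or to the newly formed ketone.
  - Retro-aldol fragmentation of the alkoxide.
  - Poor facial selectivity in the aryl addition.
- Fallback (known chemistry, the two bonds made in separate flasks): it sets out from 8 and 9. Only the iodine–magnesium exchange and the ketone addition are run, and the mixture is quenched to give dimethyl (2S,3R)-3-(5-bromo-2-chloropyridin-4-yl)-3-hydroxy-2-methoxy-2-methylbutanedioate F1. At this stage the C5 epimer can be removed by chromatography. The tertiary alcohol is capped with Me3SiOTf and 2,6-lutidine to give dimethyl (2S,3R)-3-(5-bromo-2-chloropyridin-4-yl)-2-methoxy-2-methyl-3-[(trimethylsilyl)oxy]butanedioate F2. A classical Parham cycloacylation in a magnesium-free medium (n-BuLi, THF, −100 °C) then closes the ring to methyl (5R,6S)-3-chloro-6-methoxy-6-methyl-7-oxo-5-[(trimethylsilyl)oxy]-6,7-dihydro-5H-cyclopenta[c]pyridine-5-carboxylate F3. HF·pyridine removes silicon and the route is rejoined at 13.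

Step 4.
- What may go wrong:
  - Sluggish alkylation of the crowded tertiary hydroxyl next to the silyloxy-bearing carbon.
  - Silyl migration, or silyl loss through adventitious triflic acid.
- Fallback (order of etherification and oxidation reversed): it sets out from 2. The carbinol of 2 has only a CH2 neighbour and is methylated with MeOTf and the same base, giving dimethyl (2S)-2-methoxy-2-methylbutanedioate F4. Deprotonation with lithium diisopropylamide in the presence of Me3SiCl at −100 °C (internal quench) traps the enolate before methoxide can leave, giving methyl (2S)-2,4-dimethoxy-2-methyl-4-[(trimethylsilyl)oxy]but-3-enoate F5. Rubottom oxidation with mCPBA and a mildly acidic work-up rejoins the route at 7, bypassing steps 2–5.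

Step 12.
- What may go wrong:
  - Base-induced retro-aldol opening of the β-hydroxy ketone, with loss of configuration at C5 and C6.
  - Ester hydrolysis.
  - Displacement of chloride by hydroxide.
- Fallback (alkoxide formation blocked by a protecting group): it sets out from 13, which is silylated with Et3SiOTf and 2,6-lutidine to give methyl (5R,6S)-3-chloro-6-methoxy-6-methyl-7-oxo-5-[(triethylsilyl)oxy]-6,7-dihydro-5H-cyclopenta[c]pyridine-5-carboxylate F6. Coupling with 22 gives methyl (5R,6S)-3-[(1E,3E,5S)-3,5-dimethylhepta-1,3-dien-1-yl]-6-methoxy-6-methyl-7-oxo-5-[(triethylsilyl)oxy]-6,7-dihydro-5H-cyclopenta[c]pyridine-5-carboxylate F7. HF·pyridine then rejoins the route at 23.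

**Further compounds**
F1 | step 7 | dimethyl (2S,3R)-3-(5-bromo-2-chloropyridin-4-yl)-3-hydroxy-2-methoxy-2-methylbutanedioate | COC(=O)[C@@](C)(OC)[C@@](c1cc(Cl)ncc1Br)(O)C(=O)OC
F2 | step 7 | dimethyl (2S,3R)-3-(5-bromo-2-chloropyridin-4-yl)-2-methoxy-2-methyl-3-[(trimethylsilyl)oxy]butanedioate | COC(=O)[C@@](C)(OC)[C@@](c1cc(Cl)ncc1Br)(O[Si](C)(C)C)C(=O)OC
F3 | step 7 | methyl (5R,6S)-3-chloro-6-methoxy-6-methyl-7-oxo-5-[(trimethylsilyl)oxy]-6,7-dihydro-5H-cyclopenta[c]pyridine-5-carboxylate | Clc1cc2c(cn1)C(=O)[C@@](C)(OC)[C@@]2(O[Si](C)(C)C)C(=O)OC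
F4 | step 4 | dimethyl (2S)-2-methoxy-2-methylbutanedioate | COC(=O)[C@@](C)(OC)CC(=O)OC
F5 | step 4 | methyl (2S)-2,4-dimethoxy-2-methyl-4-[(trimethylsilyl)oxy]but-3-enoate | COC(=O)[C@@](C)(OC)C=C(OC)O[Si](C)(C)C
F6 | step 12 | methyl (5R,6S)-3-chloro-6-methoxy-6-methyl-7-oxo-5-[(triethylsilyl)oxy]-6,7-dihydro-5H-cyclopenta[c]pyridine-5-carboxylate | Clc1cc2c(cn1)C(=O)[C@@](C)(OC)[C@@]2(O[Si](CC)(CC)CC)C(=O)OC
F7 | step 12 | methyl (5R,6S)-3-[(1E,3E,5S)-3,5-dimethylhepta-1,3-dien-1-yl]-6-methoxy-6-methyl-7-oxo-5-[(triethylsilyl)oxy]-6,7-dihydro-5H-cyclopenta[c]pyridine-5-carboxylate | CC[C@H](C)/C=C(C)/C=C/c1cc2c(cn1)C(=O)[C@@](C)(OC)[C@@]2(O[Si](CC)(CC)CC)C(=O)OC
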